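The unit I counted in was the half-life of Q, T, which the gamma run gave from its first reading as 0.321 h, with Q at 48.7% after 0.333 h. The theta run, on another charge, read 49.6% at that time, so I took the same T for the flask.

| flask | Q | D | remark | time |
|---|---|---|---|---|
| gamma | 0.42 M | 0.1 mol% | run made earlier |  |
| eta | 0.66 M | 0.1 mol% | run made earlier |  |
| theta | 0.30 M | 0.15 mol% | run made earlier |  |
| flask | 0.30 M | 0.1 mol% |  | 5.0 h |

| run | time / h | L / % | G / % | Q / % |
|---|---|---|---|---|
| gamma | 0.333 | 3.0 | 10.5 | 48.7 |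
| gamma | 0.667 | 3.7 | 15.8 | 25.0 |
| gamma | 1.00 | 6.8 | 15.9 | 13.2 |
| gamma | 2.00 | 7.0 | 19.6 | 2.9 |
| gamma | 4.00 | 6.3 | 20.9 | 3.3 |
| eta | 0.833 | 4.7 | 24.4 | 15.4 |
| eta | 1.50 | 6.2 | 27.3 | 7.1 |
| eta | 2.50 | 4.3 | 27.5 | 1.9 |
| eta | 3.00 | 5.1 | 29.2 | 4.4 |
| eta | 4.00 | 4.2 | 29.6 | 4.9 |
| theta | 0.333 | 3.2 | 11.4 | 49.6 |
| theta | 0.667 | 3.7 | 13.9 | 24.3 |
| theta | 1.00 | 6.7 | 17.5 | 13.9 |
| theta | 2.00 | 7.4 | 20.9 | 6.0 |
| theta | 4.00 | 5.0 | 24.7 | 3.3 |

(standard deviation of a reading: 1 percentage point)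



1. share of L in L plus G at 4.0 min
2. share of L in L plus G at 30 min
3. share of L in L plus G at 5.0 h
4. which of L and G there is more of at 5.0 h

On that scale the flask's 4.0 min is 0.208 half-lives, so I reckoned Q down by 13.4%, with L and G just rising. Its 30 min is 1.56 half-lives, with 34.0% of Q left by the same count. Next, Q levelled off: gamma read 2.9% at 2.00 h and 3.3% at 4.00 h.

I assumed that L and G both draw on Q, so that L/G is a ratio of two rates and holds from the first rung on: the selectivity of kinetic control. I therefore multiplied L/G, from each run's summed readings, by the concentration of D, [D], which gave 0.136 mM for gamma, 0.117 mM for eta and 0.132 mM for theta. Their mean is D\*, 0.129 mM, the selectivity concentration, and the share of L in L plus G is D\*/(D\*+[D]). The flask has [D] = 0.300 mM, so my share was 30.0% at each time, with G ahead because [D] exceeds D\*.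

The forecast gave 29%, 28% and 24%, within 16% to 32% for the last, with G ahead, on the ground that “G is catalysed and L is less so”; unlike mine, its share falls late.

    Q ⇌ J (K = 3.90, k = 2.40 × 10⁻⁴ s⁻¹)
    Q ⇌ L (K = 4.70, k = 3.30 × 10⁻⁵ s⁻¹)
    Q + D ⇌ G + D, rate k3*[Q]*[D] forward; the back reaction follows from the equilibrium constant (K = 21.0, k = 0.270 L mol⁻¹ s⁻¹)
    Q → X (k = 2.10 × 10⁻⁴ s⁻¹)

The flask gave 28.9%, 28.9% and 28.0%, with G at 17.7% and L at 6.89%. The step from Q to X, which had made 48.5% of X by 5.00 h, makes no difference to that last share. A neighbouring flask charged with 0.075 M of Q at the same loading has [D] = 0.0750 mM, less than D\*, so D\* gives 63.2%, and that flask gave 62.0% at 4.0 min. At 5.00 h that neighbour had L ahead, 7.87% against 5.26% of G.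

The runs were generated by integration for an exercise.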